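Ring A is built last, not bought. Its C5–C6–C7–C8 run, four oxygenated carbons with C5-OH para to C8-OMe, is the imprint of dimethyl squarate. C4a=C8a is the C5=C6 enol-ether bond of a monocyclic 2-aryl-4H-pyran-4-one. The key step heats a 4-(4-oxopyran-2-yl)-2,3,4-trimethoxycyclobutenone. 4π ring opening to a dienylketene, 6π closure onto the pyranone and enolisation form the C5–C4a bond, close the hexasubstituted benzene ring and release the 5-OH free beside three methyl ethers. No selective O-demethylation or arene oxidation is needed. The precursor comes from one C–C bond (C8–C8a) between the metalated pyranone and squarate.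

Key step: step 4

Remark: the SMILES contains no stereocentre and no stereogenic double bond. Tamadone is achiral, so the demand for a single enantiomer is met without any stereocontrol. Flavone numbering is used for the target and pyranone numbering for compound 6.

Step 1
Reactants: 1 2',4'-dihydroxyacetophenone
Product: 2 1-[2,4-bis(benzyloxy)phenyl]ethan-1-one
Conditions: BnBr (2.4 equiv), K2CO3 (3 equiv), KI (cat.), DMF, 80 °C
Reagents that add atoms: benzyl bromide, BrCc1ccccc1
Why: Williamson ether synthesis in which heat and excess base also alkylate the hydrogen-bonded 2'-OH, and the benzyl ethers should tolerate the amide bases, TFA, MeOTf and 110 °C that follow and leave by hydrogenolysis at the end.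

Step 2
Reactants: 2 1-[2,4-bis(benzyloxy)phenyl]ethan-1-one; 3 (E)-3-ethoxyacryloyl chloride
Product: 6 2-[2,4-bis(benzyloxy)phenyl]-4H-pyran-4-one, via lithium enolate 4 (not isolated), via ethoxy enedione 5 (not isolated)
Conditions: LiHMDS (2.1 equiv), THF, −78 °C; 3 (1.0 equiv, slow addition), −78 → 0 °C; aq NH4Cl; crude 5, TFA, CH2Cl2, rt
Reagents that add atoms: none
Why: Claisen-type C-acylation of a ketone lithium enolate by an acid chloride (the second equivalent of base takes up the acidic 1,3-diketone), then acid-catalysed 6-endo oxa-Michael addition of the enol oxygen to the β-ethoxy enone and loss of ethanol, which is the standard γ-pyrone synthesis from alkoxymethylene 1,3-diketones.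

Step 3
Reactants: 6 2-[2,4-bis(benzyloxy)phenyl]-4H-pyran-4-one; 7 dimethyl squarate (3,4-dimethoxycyclobut-3-ene-1,2-dione)
Product: 10 4-{6-[2,4-bis(benzyloxy)phenyl]-4-oxo-4H-pyran-2-yl}-2,3,4-trimethoxycyclobut-2-en-1-one (racemic), via 6-lithiopyranone 8 (not isolated), via lithium alkoxide 9 (not isolated)
Conditions: TMPH, n-BuLi, THF, −78 → 0 → −78 °C (LiTMP, 1.1 equiv); 6, −78 °C, 15 min; cannula into 7 (1.2 equiv), THF, −78 °C; MeOTf (1.1 equiv), −78 → −20 °C; aq NaHCO3
Reagents that add atoms: methyl trifluoromethanesulfonate, COS(=O)(=O)C(F)(F)F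
Why: C–H lithiation by a hindered, non-nucleophilic amide at C6–H, the only ring C–H α to O1 and the most acidic one (the site at which chromones and N-alkyl-4-pyridones are metalated), then 1,2-addition of the vinyllithium to one of the two equivalent carbonyl groups of 7 and O-methylation of the tertiary lithium alkoxide, which should outrun the neutral pyranone carbonyl for the single equivalent of MeOTf; the new quaternary stereocentre forms racemic and is erased in step 4.

Step 4
Reactants: 10 4-{6-[2,4-bis(benzyloxy)phenyl]-4-oxo-4H-pyran-2-yl}-2,3,4-trimethoxycyclobut-2-en-1-one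
Product: 13 2-[2,4-bis(benzyloxy)phenyl]-5-hydroxy-6,7,8-trimethoxy-4H-chromen-4-one, via dienylketene 11 (not isolated), via cyclohexadienone 12 (not isolated)
Conditions: PhMe (0.02 M, degassed), 110 °C
Reagents that add atoms: none
Why: Moore-type ring expansion: at 110 °C the strained C1–C4 bond of 10 breaks in a conrotatory 4π electrocyclic opening to dienylketene 11, in which the donor 4-OMe turns outward and the π-acceptor pyranyl group inward (Z), next to the ketene, and because opening is reversible a wrong rotation is corrected. Ring A then closes by a disrotatory 6π electrocyclisation (six-membered carbocycle, C5–C4a bond) in which the electrophilic ketene carbon meets pyranone C5, the nucleophilic β-carbon of the O1–C6=C5 enol ether, a matched polarity. Dienone 12 holds the only new stereocentre (C4a–H, racemic, uncontrolled and irrelevant), which lies between two carbonyl groups and is erased at once by enolisation to the aromatic 5-OH chelated to C4=O, and this makes the cascade irreversible. The selectivity needed is regiochemical: closure can reach only C5 of the pyranone because the other neighbour of C6 is ring O1, and the 4-OMe blocks the furanone path that is open to free 4-hydroxy analogues. The oxygen pattern is stored in 10: the carbon methylated in step 3 becomes C8-OMe beside C8a–O1, the two squarate methoxy carbons become C7 and C6, and the ketene carbonyl becomes the free 5-OH. The closest known cases are the same expansions of 4-(dihydropyranyl)-, 4-furyl- and 4-aryl-4-alkoxycyclobutenones to hydroquinone monoethers.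

Step 5
Reactants: 13 2-[2,4-bis(benzyloxy)phenyl]-5-hydroxy-6,7,8-trimethoxy-4H-chromen-4-one
Product: 14 Tamadone, 2-(2,4-dihydroxyphenyl)-5-hydroxy-6,7,8-trimethoxy-4H-chromen-4-one
Conditions: H2 (1 atm), 10% Pd/C, EtOAc–MeOH, rt
Reagents that add atoms: none
Why: Hydrogenolysis of aryl benzyl ethers, under which the cross-conjugated C2=C3 bond of a flavone, the methyl ethers and the chelated 5-OH should stay untouched at 1 atm and rt.

Compound list
1 | 2',4'-dihydroxyacetophenone | CC(=O)c1ccc(O)cc1O | starting material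
2 | 1-[2,4-bis(benzyloxy)phenyl]ethan-1-one | CC(=O)c1ccc(OCc2ccccc2)cc1OCc1ccccc1 | intermediate
3 | (E)-3-ethoxyacryloyl chloride | CCO/C=C/C(=O)Cl | starting material
4 | lithium enolate of 2 (not isolated) | C=C(O[Li])c1ccc(OCc2ccccc2)cc1OCc1ccccc1 | intermediate
5 | (E)-1-[2,4-bis(benzyloxy)phenyl]-5-ethoxypent-4-ene-1,3-dione (largely enolised, carried on crude) | CCO/C=C/C(=O)CC(=O)c1ccc(OCc2ccccc2)cc1OCc1ccccc1 | intermediate
6 | 2-[2,4-bis(benzyloxy)phenyl]-4H-pyran-4-one | O=c1ccoc(-c2ccc(OCc3ccccc3)cc2OCc2ccccc2)c1 | intermediate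
7 | dimethyl squarate (3,4-dimethoxycyclobut-3-ene-1,2-dione) | COC1=C(OC)C(=O)C1=O | starting material
8 | 2-[2,4-bis(benzyloxy)phenyl]-6-lithio-4H-pyran-4-one (not isolated) | [Li]c1cc(=O)cc(-c2ccc(OCc3ccccc3)cc2OCc2ccccc2)o1 | intermediate
9 | lithium alkoxide of the 1,2-adduct of 8 and 7 (racemic, not isolated) | COC1=C(OC)C(O[Li])(c2cc(=O)cc(-c3ccc(OCc4ccccc4)cc3OCc3ccccc3)o2)C1=O | intermediate
10 | 4-{6-[2,4-bis(benzyloxy)phenyl]-4-oxo-4H-pyran-2-yl}-2,3,4-trimethoxycyclobut-2-en-1-one (racemic) | COC1=C(OC)C(OC)(c2cc(=O)cc(-c3ccc(OCc4ccccc4)cc3OCc3ccccc3)o2)C1=O | intermediate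
11 | (Z)-4-{6-[2,4-bis(benzyloxy)phenyl]-4-oxo-4H-pyran-2-yl}-2,3,4-trimethoxybuta-1,3-dien-1-one, the dienylketene (not isolated) | O=C=C(OC)/C(OC)=C(OC)\c1cc(=O)cc(-c2ccc(OCc3ccccc3)cc2OCc2ccccc2)o1 | intermediate
12 | 2-[2,4-bis(benzyloxy)phenyl]-6,7,8-trimethoxy-4aH-chromene-4,5-dione (racemic at C4a, not isolated) | COC1=C(OC)C(=O)C2C(=O)C=C(c3ccc(OCc4ccccc4)cc3OCc3ccccc3)OC2=C1OC | intermediate
13 | 2-[2,4-bis(benzyloxy)phenyl]-5-hydroxy-6,7,8-trimethoxy-4H-chromen-4-one | COc1c(OC)c(O)c2c(=O)cc(-c3ccc(OCc4ccccc4)cc3OCc3ccccc3)oc2c1OC | intermediate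
14 | Tamadone, 2-(2,4-dihydroxyphenyl)-5-hydroxy-6,7,8-trimethoxy-4H-chromen-4-one (achiral) | COc1c(OC)c(O)c2c(=O)cc(-c3ccc(O)cc3O)oc2c1OC | target

Total step count: 5. Longest linear sequence: 5 steps (1 → 14).

Steps most likely to fail

Step 3.
- **What may go wrong:** Metalation may occur at the wrong ring position (C3 or C5, guided by the carbonyl oxygen or the 2'-benzyloxy group), followed by β-elimination and ring opening. The lithiated pyranone may add to itself. MeOTf may O-methylate the pyranone carbonyl.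
- **Fallback:** It sets out from 6 and 7 and comes back at 10. It separates the choice of site from the making of the nucleophile.
  - 6 is zincated with TMP2Zn·2MgCl2·2LiCl (THF, −30 °C). MgCl2 occupies the carbonyl oxygen, so the base is left with the most acidic C–H, and the covalent C–Zn bond resists ring opening and self-addition. This gives bis{6-[2,4-bis(benzyloxy)phenyl]-4-oxo-4H-pyran-2-yl}zinc F1.
  - Iodine converts it into 2-[2,4-bis(benzyloxy)phenyl]-6-iodo-4H-pyran-4-one F2.
  - Iodine–magnesium exchange with i-PrMgCl·LiCl (THF, −78 °C) gives {6-[2,4-bis(benzyloxy)phenyl]-4-oxo-4H-pyran-2-yl}magnesium chloride F3 with no amide base present.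
  - Addition to 7 and an NH4Cl quench give 4-{6-[2,4-bis(benzyloxy)phenyl]-4-oxo-4H-pyran-2-yl}-4-hydroxy-2,3-dimethoxycyclobut-2-en-1-one F4.
  - MeI/Ag2O (MeCN, rt) methylates F4 under neutral conditions to 10, so no MeOTf meets the pyranone.

Step 4.
- **What may go wrong:** The dienylketene may be diverted (dimerisation, capture by traces of water, polymerisation) before it closes, because closure costs the cross-conjugated stabilisation of the pyranone.
- **Fallback:** It sets out from 7 and comes back at 14. The ring expansion is moved to a plain enol ether, where it is fully precedented, and ring C is closed afterwards by the chalcone route.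
  - Ethyl vinyl ether and t-BuLi (THF, −78 → 0 °C) give 1-ethoxyvinyllithium F5.
  - Addition to 7 at −78 °C and MeOTf give 4-(1-ethoxyvinyl)-2,3,4-trimethoxycyclobut-2-en-1-one F6.
  - Heating in toluene gives 5-ethoxy-2,3,4-trimethoxyphenol F7.
  - C-acetylation at the only free ring position (Ac2O, BF3·OEt2, 80 °C) gives 1-(2-ethoxy-6-hydroxy-3,4,5-trimethoxyphenyl)ethan-1-one F8.
  - Claisen–Schmidt condensation with commercial 2,4-bis(benzyloxy)benzaldehyde (KOH, EtOH) gives (E)-3-[2,4-bis(benzyloxy)phenyl]-1-(2-ethoxy-6-hydroxy-3,4,5-trimethoxyphenyl)prop-2-en-1-one F9.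
  - I2 (cat.), DMSO, 130 °C gives 2-[2,4-bis(benzyloxy)phenyl]-5-ethoxy-6,7,8-trimethoxy-4H-chromen-4-one F10.
  - BCl3 (CH2Cl2, −78 → 0 °C) removes the carbonyl-chelated 5-O-ethyl group and both benzyl groups to give 14.

Step 2.
- **What may go wrong:** O-acylation of the enolate may replace C-acylation, and the free silylamide may consume the acid chloride.
- **Fallback:** It sets out from 2 and comes back at 6. The C3 acylating agent is replaced by a C2 unit and then a C1 unit.
  - Claisen condensation of 2 with ethyl acetate (NaH, THF, reflux) gives 1-[2,4-bis(benzyloxy)phenyl]butane-1,3-dione F11.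
  - LDA (2.2 equiv, THF, −78 → 0 °C) gives the dilithio dianion of this diketone F12.
  - Ethyl formate acylates F12 only at the terminal carbon, and after an aq HCl quench this gives 5-[2,4-bis(benzyloxy)phenyl]-3,5-dioxopentanal F13.
  - TFA in CH2Cl2 cyclodehydrates F13 to 6.

Further compounds
F1 | step 3 | bis{6-[2,4-bis(benzyloxy)phenyl]-4-oxo-4H-pyran-2-yl}zinc | O=c1cc(-c2ccc(OCc3ccccc3)cc2OCc2ccccc2)oc([Zn]c2cc(=O)cc(-c3ccc(OCc4ccccc4)cc3OCc3ccccc3)o2)c1
F2 | step 3 | 2-[2,4-bis(benzyloxy)phenyl]-6-iodo-4H-pyran-4-one | O=c1cc(I)oc(-c2ccc(OCc3ccccc3)cc2OCc2ccccc2)c1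
F3 | step 3 | {6-[2,4-bis(benzyloxy)phenyl]-4-oxo-4H-pyran-2-yl}magnesium chloride | Cl[Mg]c1cc(=O)cc(-c2ccc(OCc3ccccc3)cc2OCc2ccccc2)o1
F4 | step 3 | 4-{6-[2,4-bis(benzyloxy)phenyl]-4-oxo-4H-pyran-2-yl}-4-hydroxy-2,3-dimethoxycyclobut-2-en-1-one (racemic) | COC1=C(OC)C(O)(c2cc(=O)cc(-c3ccc(OCc4ccccc4)cc3OCc3ccccc3)o2)C1=O
F5 | step 4 | 1-ethoxyvinyllithium | [Li]C(=C)OCC
F6 | step 4 | 4-(1-ethoxyvinyl)-2,3,4-trimethoxycyclobut-2-en-1-one (racemic) | C=C(OCC)C1(OC)C(OC)=C(OC)C1=O
F7 | step 4 | 5-ethoxy-2,3,4-trimethoxyphenol | CCOc1cc(O)c(OC)c(OC)c1OC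
F8 | step 4 | 1-(2-ethoxy-6-hydroxy-3,4,5-trimethoxyphenyl)ethan-1-one | CCOc1c(C(C)=O)c(O)c(OC)c(OC)c1OC
F9 | step 4 | (E)-3-[2,4-bis(benzyloxy)phenyl]-1-(2-ethoxy-6-hydroxy-3,4,5-trimethoxyphenyl)prop-2-en-1-one | CCOc1c(C(=O)/C=C/c2ccc(OCc3ccccc3)cc2OCc2ccccc2)c(O)c(OC)c(OC)c1OC
F10 | step 4 | 2-[2,4-bis(benzyloxy)phenyl]-5-ethoxy-6,7,8-trimethoxy-4H-chromen-4-one | CCOc1c(OC)c(OC)c(OC)c2oc(-c3ccc(OCc4ccccc4)cc3OCc3ccccc3)cc(=O)c12
F11 | step 2 | 1-[2,4-bis(benzyloxy)phenyl]butane-1,3-dione | CC(=O)CC(=O)c1ccc(OCc2ccccc2)cc1OCc1ccccc1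
F12 | step 2 | dilithio dianion of F11 (chelated Z enolate) | C=C(O[Li])/C=C(\O[Li])c1ccc(OCc2ccccc2)cc1OCc1ccccc1
F13 | step 2 | 5-[2,4-bis(benzyloxy)phenyl]-3,5-dioxopentanal | O=CCC(=O)CC(=O)c1ccc(OCc2ccccc2)cc1OCc1ccccc1
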